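**Plan**

- Retrosynthesis: the enol-ether bond O1–C6 of the dihydropyran is cut first, then the furan ring of the benzofuran (aryl–alkyne bond and furan O–C2 bond), then the C2–C3 bond between the two stereocentres (aldol), and last the alkenyl–alkynyl and acyl–N bonds of the chain.
- Forward: the chain is joined by a Negishi ethynylation and an auxiliary-controlled syn-aldol, the benzofuran ring is built on the terminal alkyne by Sonogashira coupling and 5-endo closure, and the dihydropyran ring is closed last by a dehydrogenative 6-endo C–O bond formation, followed by desilylation.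
- Enabling feature: C5=C6 of the pyran is a 1,1-disubstituted alkene conjugated with the benzofuran ring, and C6 is its unsubstituted terminus, five atoms from the C2 hydroxyl. One-electron oxidation of this 2-alkenylbenzofuran lets the hydroxyl add to C6, the radical at C5 being stabilised by the benzofuran, and loss of H2 gives the enol ether.
- Stereochemistry: C2 (R) and C3 (S), trans, both come from one boron aldol under control of (R)-4-benzyl-1,3-oxazolidin-2-one; no later step touches them.

Key step: step 10

Assumption: 4-bromopent-4-enoic acid and the tert-butyldimethylsilyl ether of vanillin are taken as catalogue compounds.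

**Route**

Step 1
Reactants: 1 4-bromopent-4-enoic acid; 2 (R)-4-benzyl-1,3-oxazolidin-2-one
Product: 4 (R)-4-benzyl-3-(4-bromopent-4-enoyl)-1,3-oxazolidin-2-one, via mixed pivalic anhydride 3 (not isolated)
Conditions: PivCl, Et3N, THF, −20 °C; then 2, LiCl, −20 °C to rt
Reagents that add atoms: none
Why: N-acylation of the LiCl-activated oxazolidinone by the mixed pivalic anhydride (standard loading of an Evans auxiliary) should give the imide without touching the vinyl bromide.

Step 2
Reactants: 4 (R)-4-benzyl-3-(4-bromopent-4-enoyl)-1,3-oxazolidin-2-one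
Product: 5 (R)-4-benzyl-3-(4-methylidenehex-5-ynoyl)-1,3-oxazolidin-2-one
Conditions: HC≡CMgBr, ZnBr2 (excess), THF, 0 °C; then 4, Pd(PPh3)4 (5 mol %), THF, rt
Reagents that add atoms: ethynylmagnesium bromide, C#C[Mg]Br
Why: Negishi coupling of the 2-bromo-1-alkene with ethynylzinc bromide under zerovalent palladium should give the terminal 2-substituted 1,3-enyne directly, the imide being inert to the organozinc.

Step 3
Reactants: 5 (R)-4-benzyl-3-(4-methylidenehex-5-ynoyl)-1,3-oxazolidin-2-one; 6 4-[(tert-butyldimethylsilyl)oxy]-3-methoxybenzaldehyde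
Product: 9 (4R)-4-benzyl-3-[(2R,3R)-3-{4-[(tert-butyldimethylsilyl)oxy]-3-methoxyphenyl}-3-hydroxy-2-(2-methylidenebut-3-yn-1-yl)propanoyl]-1,3-oxazolidin-2-one, via Z-boron enolate 7 (not isolated), via boron aldolate 8 (not isolated)
Conditions: Bu2BOTf, iPr2NEt, CH2Cl2, −78 to 0 °C; then 6, −78 to 0 °C; then pH 7 buffer, MeOH, 30% H2O2, 0 °C
Reagents that add atoms: none
Why: In this Evans syn-aldol the Z-boron enolate should react through a closed Zimmerman–Traxler chair on the face away from the benzyl group of the (R)-auxiliary, which sets the (2R,3R) pair of the acyl chain (later C3 and C2 of the pyran, trans) in one step.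

Step 4
Reactants: 9 the syn-aldol imide
Product: 10 (1R,2S)-1-{4-[(tert-butyldimethylsilyl)oxy]-3-methoxyphenyl}-2-(2-methylidenebut-3-yn-1-yl)propane-1,3-diol
Conditions: LiBH4, MeOH (1 equiv), THF, 0 °C; aq. NH4Cl
Reagents that add atoms: none
Why: Reductive cleavage of the N-acyl oxazolidinone by LiBH4 should give the 1,3-diol and return the auxiliary, while the aryl silyl ether, the enyne and both stereocentres are inert.

Step 5
Reactants: 10 the 1,3-diol
Product: 11 (2S,3R)-3-{4-[(tert-butyldimethylsilyl)oxy]-3-methoxyphenyl}-3-hydroxy-2-(2-methylidenebut-3-yn-1-yl)propyl acetate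
Conditions: AcCl (1.05 equiv), 2,4,6-collidine, CH2Cl2, −78 °C
Reagents that add atoms: acetyl chloride, CC(=O)Cl
Why: Kinetically selective acylation of the primary hydroxyl over the hindered secondary benzylic one at low temperature should give the monoacetate and so remove the only competing nucleophile for the later ring closure.

Step 6
Reactants: 12 1,4-diiodo-2,5-dimethoxybenzene
Product: 14 1-(4-iodo-2,5-dimethoxyphenyl)ethanone, via (4-iodo-2,5-dimethoxyphenyl)lithium 13 (not isolated)
Conditions: n-BuLi (1.0 equiv), THF, −78 °C; then MeC(O)N(OMe)Me, −78 °C to rt; aq. NH4Cl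
Reagents that add atoms: N-methoxy-N-methylacetamide, CC(=O)N(C)OC
Why: A single iodine–lithium exchange on the symmetrical diiodide followed by Weinreb ketone synthesis should fix the 1,2,4,5-substitution pattern without any regiochemical ambiguity.

Step 7
Reactants: 14 1-(4-iodo-2,5-dimethoxyphenyl)ethanone
Product: 15 1-(2,5-dihydroxy-4-iodophenyl)ethanone
Conditions: BBr3 (3 equiv), CH2Cl2, −78 °C to rt; then H2O
Reagents that add atoms: none
Why: Lewis-acid cleavage of both aryl methyl ethers by BBr3 should free the hydroquinone while aryl iodide and ketone survive.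

Step 8
Reactants: 11 the enyne monoacetate; 15 1-(2,5-dihydroxy-4-iodophenyl)ethanone
Product: 17 (2S,3R)-2-[2-(6-acetyl-5-hydroxy-1-benzofuran-2-yl)prop-2-en-1-yl]-3-{4-[(tert-butyldimethylsilyl)oxy]-3-methoxyphenyl}-3-hydroxypropyl acetate, via o-alkynylphenol 16 (not isolated)
Conditions: Pd(PPh3)2Cl2 (5 mol %), CuI (10 mol %), Et3N, DMF, argon, rt then 60 °C
Reagents that add atoms: none
Why: Sonogashira coupling of the aryl iodide with the terminal enyne followed by 5-endo-dig attack of the ortho hydroxyl on the alkyne (Castro–Stephens-type heteroannulation) should build the 2-alkenylbenzofuran, since only the hydroxyl next to the alkyne can close the furan and the ketone-chelated one remains as the phenol.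

Step 9
Reactants: 17 the hydroxybenzofuran
Product: 18 (2S,3R)-2-[2-{6-acetyl-5-[(tert-butyldimethylsilyl)oxy]-1-benzofuran-2-yl}prop-2-en-1-yl]-3-{4-[(tert-butyldimethylsilyl)oxy]-3-methoxyphenyl}-3-hydroxypropyl acetate
Conditions: TBSCl (1.2 equiv), Et3N, CH2Cl2/DMF, 0 °C to rt
Reagents that add atoms: tert-butyldimethylsilyl chloride, CC(C)(C)[Si](C)(C)Cl
Why: With an amine base and no nucleophilic catalyst only the acidic phenol should be silylated (chemoselective O-silylation), so the hindered secondary alcohol stays free and the phenol can no longer quench the oxidised benzofuran in the next step.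

Step 10
Reactants: 18 the bis-silyl ether alkenol
Product: 19 [(2R,3S)-5-{6-acetyl-5-[(tert-butyldimethylsilyl)oxy]-1-benzofuran-2-yl}-2-{4-[(tert-butyldimethylsilyl)oxy]-3-methoxyphenyl}-3,4-dihydro-2H-pyran-3-yl]methyl acetate
Conditions: 9-mesityl-10-methylacridinium tetrafluoroborate (5 mol %), Co(dmgH)2(py)Cl (5 mol %), MeCN (0.02 M), 450 nm LEDs, argon, rt
Reagents that add atoms: none
Why: Proposed new method: the photoexcited acridinium should oxidise the 2-alkenylbenzofuran of 18 to its radical cation, the C2 hydroxyl should add to the terminal carbon C6 to leave the benzofuran-stabilised tertiary radical at C5, and divalent cobalt should take up this radical and release the C6 hydrogen, so that cobalt hydride and proton end as H2 while the reduced acridine returns trivalent cobalt to the divalent state. The closest known reaction types are the acceptorless dehydrogenative anti-Markovnikov coupling of α-substituted styrenes with alcohols under acridinium/Co(dmgH)2(py)Cl catalysis (intermolecular) and the acridinium-catalysed anti-Markovnikov hydroetherification of alkenols; their merger on a tethered alcohol and a heteroaryl alkene is the untested part. The dihydropyran closes in the 6-endo-trig mode, because the anti-Markovnikov attack that gives the stabilised C5 radical is also the one that gives the six-membered ring, whereas 5-exo attack at C5 would leave a primary radical. No stereocentre is formed and C2 and C3 are outside the reacting π-system, so the trans relationship from the aldol should be carried over unchanged. The step needs site selectivity of oxidation (the alkenylbenzofuran before the silyloxy-methoxy-aryl ring, favoured by conjugation of the alkene with the benzofuran and by fast irreversible cyclisation of that radical cation), a single nucleophile (only the C2 hydroxyl is free) and regioselective hydrogen loss (the C6–H bond α to oxygen is the weaker one and its loss gives the enol ether conjugated with the benzofuran, not the allyl ether from C4–H).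

Step 11
Reactants: 19 the bis-silyl dihydropyran
Product: 20 propolis-benzofuran A, [(2R,3S)-5-(6-acetyl-5-hydroxy-1-benzofuran-2-yl)-2-(4-hydroxy-3-methoxyphenyl)-3,4-dihydro-2H-pyran-3-yl]methyl acetate
Conditions: TBAF (2.2 equiv), AcOH (2.5 equiv), THF, 0 °C
Reagents that add atoms: none
Why: Fluoride cleavage of the two aryl silyl ethers, buffered with acetic acid so that no phenoxide can open the pyran through a para-quinone methide or attack the primary acetate, should release the target with both stereocentres intact.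

**Compound list**

1 | 4-bromopent-4-enoic acid | C=C(Br)CCC(=O)O | starting material
2 | (R)-4-benzyl-1,3-oxazolidin-2-one | O=C1N[C@H](Cc2ccccc2)CO1 | starting material
3 | 4-bromopent-4-enoic pivalic anhydride | C=C(Br)CCC(=O)OC(=O)C(C)(C)C | intermediate (not isolated)
4 | (R)-4-benzyl-3-(4-bromopent-4-enoyl)-1,3-oxazolidin-2-one | C=C(Br)CCC(=O)N1C(=O)OC[C@H]1Cc1ccccc1 | intermediate
5 | (R)-4-benzyl-3-(4-methylidenehex-5-ynoyl)-1,3-oxazolidin-2-one | C#CC(=C)CCC(=O)N1C(=O)OC[C@H]1Cc1ccccc1 | intermediate
6 | 4-[(tert-butyldimethylsilyl)oxy]-3-methoxybenzaldehyde | COc1cc(C=O)ccc1O[Si](C)(C)C(C)(C)C | starting material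
7 | (Z)-dibutylboron enolate of 5 | C#CC(=C)C/C=C(\OB(CCCC)CCCC)N1C(=O)OC[C@H]1Cc1ccccc1 | intermediate (not isolated)
8 | dibutylboron aldolate of 9 | COc1cc([C@H](OB(CCCC)CCCC)[C@@H](CC(=C)C#C)C(=O)N2C(=O)OC[C@H]2Cc2ccccc2)ccc1O[Si](C)(C)C(C)(C)C | intermediate (not isolated)
9 | (4R)-4-benzyl-3-[(2R,3R)-3-{4-[(tert-butyldimethylsilyl)oxy]-3-methoxyphenyl}-3-hydroxy-2-(2-methylidenebut-3-yn-1-yl)propanoyl]-1,3-oxazolidin-2-one | COc1cc([C@H](O)[C@@H](CC(=C)C#C)C(=O)N2C(=O)OC[C@H]2Cc2ccccc2)ccc1O[Si](C)(C)C(C)(C)C | intermediate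
10 | (1R,2S)-1-{4-[(tert-butyldimethylsilyl)oxy]-3-methoxyphenyl}-2-(2-methylidenebut-3-yn-1-yl)propane-1,3-diol | COc1cc([C@H](O)[C@@H](CC(=C)C#C)CO)ccc1O[Si](C)(C)C(C)(C)C | intermediate
11 | (2S,3R)-3-{4-[(tert-butyldimethylsilyl)oxy]-3-methoxyphenyl}-3-hydroxy-2-(2-methylidenebut-3-yn-1-yl)propyl acetate | COc1cc([C@H](O)[C@@H](CC(=C)C#C)COC(C)=O)ccc1O[Si](C)(C)C(C)(C)C | intermediate
12 | 1,4-diiodo-2,5-dimethoxybenzene | COc1cc(I)c(OC)cc1I | starting material
13 | (4-iodo-2,5-dimethoxyphenyl)lithium | [Li]c1cc(OC)c(I)cc1OC | intermediate (not isolated)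
14 | 1-(4-iodo-2,5-dimethoxyphenyl)ethanone | CC(=O)c1cc(OC)c(I)cc1OC | intermediate
15 | 1-(2,5-dihydroxy-4-iodophenyl)ethanone | CC(=O)c1cc(O)c(I)cc1O | intermediate
16 | (2S,3R)-2-[4-(4-acetyl-2,5-dihydroxyphenyl)-2-methylidenebut-3-yn-1-yl]-3-{4-[(tert-butyldimethylsilyl)oxy]-3-methoxyphenyl}-3-hydroxypropyl acetate | COc1cc([C@H](O)[C@@H](CC(=C)C#Cc2cc(O)c(C(C)=O)cc2O)COC(C)=O)ccc1O[Si](C)(C)C(C)(C)C | intermediate (not isolated)
17 | (2S,3R)-2-[2-(6-acetyl-5-hydroxy-1-benzofuran-2-yl)prop-2-en-1-yl]-3-{4-[(tert-butyldimethylsilyl)oxy]-3-methoxyphenyl}-3-hydroxypropyl acetate | COc1cc([C@H](O)[C@@H](CC(=C)c2cc3cc(O)c(C(C)=O)cc3o2)COC(C)=O)ccc1O[Si](C)(C)C(C)(C)C | intermediate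
18 | (2S,3R)-2-[2-{6-acetyl-5-[(tert-butyldimethylsilyl)oxy]-1-benzofuran-2-yl}prop-2-en-1-yl]-3-{4-[(tert-butyldimethylsilyl)oxy]-3-methoxyphenyl}-3-hydroxypropyl acetate | COc1cc([C@H](O)[C@@H](CC(=C)c2cc3cc(O[Si](C)(C)C(C)(C)C)c(C(C)=O)cc3o2)COC(C)=O)ccc1O[Si](C)(C)C(C)(C)C | intermediate
19 | [(2R,3S)-5-{6-acetyl-5-[(tert-butyldimethylsilyl)oxy]-1-benzofuran-2-yl}-2-{4-[(tert-butyldimethylsilyl)oxy]-3-methoxyphenyl}-3,4-dihydro-2H-pyran-3-yl]methyl acetate | COc1cc([C@@H]2OC=C(c3cc4cc(O[Si](C)(C)C(C)(C)C)c(C(C)=O)cc4o3)C[C@H]2COC(C)=O)ccc1O[Si](C)(C)C(C)(C)C | intermediate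
20 | propolis-benzofuran A, [(2R,3S)-5-(6-acetyl-5-hydroxy-1-benzofuran-2-yl)-2-(4-hydroxy-3-methoxyphenyl)-3,4-dihydro-2H-pyran-3-yl]methyl acetate | COc1cc([C@@H]2OC=C(c3cc4cc(O)c(C(C)=O)cc4o3)C[C@H]2COC(C)=O)ccc1O | target

**Step count and risks**

Total step count: 11. Longest linear sequence: 9 steps (steps 1–5 and 8–11, from acid 1).

Steps most likely to fail:

1. Step 10 (the step labelled as a proposed new method). The hole may settle on the electron-rich silyloxy-methoxy-aryl ring, leading to dehydrogenation of the benzylic alcohol or C–C fragmentation next to it. The product enol ether, which is easier to oxidise than 18, may be re-oxidised or photodegraded. Hydrogen may also be lost from C4, giving the allylic ether isomer. Fallback with known chemistry, from 18 back to 19: Rh(PPh3)3Cl-catalysed anti-Markovnikov hydroboration of the 1,1-disubstituted alkene with catecholborane (the aryl ketone is tolerated) and buffered H2O2 oxidation should give the primary alcohol F1 as both C5 epimers. Oxidation of its primary hydroxyl with catalytic TEMPO and N-chlorosuccinimide should give the aldehyde, which closes on the C2 hydroxyl to the lactol F2. Dehydration of the lactol with MsCl/Et3N, eased by the benzofuran-activated C5–H, should give 19.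

2. Step 8. The electron-rich iodohydroquinone may be oxidised and the enyne may undergo Glaser-type homocoupling under CuI/amine; the reaction may stall at the uncyclised alkynylphenol; the conjugated enyne may polymerise on heating. Fallback, from 15 (with 11) back to 17: acetylation of the non-chelated hydroxyl of 15 (Ac2O, pyridine, 0 °C) should give 5-acetyl-4-hydroxy-2-iodophenyl acetate F3, which is no longer a hydroquinone. Sonogashira coupling with 11 at rt (Pd(PPh3)2Cl2, CuI, Et3N) should give the alkynyl aryl acetate F4 without heating. Aminolysis of the aryl acetate with one equivalent of pyrrolidine (the alkyl acetate reacts far more slowly) should give 16, now isolated. A separate π-acid cycloisomerisation with AuCl3 (5-endo-dig hydroalkoxylation) should close the furan to 17.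

3. Step 9. The secondary benzylic hydroxyl may be silylated in competition, the hydrogen-bonded phenol may react incompletely, and the aryl silyl ether next to the acetyl group may hydrolyse on purification. Fallback, from 17 to 20: Williamson allylation (allyl bromide, K2CO3, acetone), which is specific for the phenol by acidity, should give the allyl ether F5. Ring closure under the conditions of step 10 should give the dihydropyran F6. Deallylation with Pd(PPh3)4/morpholine should give the mono-silyl ether F7, and buffered TBAF/AcOH as in step 11 should give 20.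

Further compounds
F1 | step 10 | (2S,3R)-2-[2-{6-acetyl-5-[(tert-butyldimethylsilyl)oxy]-1-benzofuran-2-yl}-3-hydroxypropyl]-3-{4-[(tert-butyldimethylsilyl)oxy]-3-methoxyphenyl}-3-hydroxypropyl acetate (both epimers at the new centre) | COc1cc([C@H](O)[C@@H](CC(CO)c2cc3cc(O[Si](C)(C)C(C)(C)C)c(C(C)=O)cc3o2)COC(C)=O)ccc1O[Si](C)(C)C(C)(C)C
F2 | step 10 | [(2R,3S)-5-{6-acetyl-5-[(tert-butyldimethylsilyl)oxy]-1-benzofuran-2-yl}-2-{4-[(tert-butyldimethylsilyl)oxy]-3-methoxyphenyl}-6-hydroxyoxan-3-yl]methyl acetate (epimers at C5 and C6) | COc1cc([C@@H]2OC(O)C(c3cc4cc(O[Si](C)(C)C(C)(C)C)c(C(C)=O)cc4o3)C[C@H]2COC(C)=O)ccc1O[Si](C)(C)C(C)(C)C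
F3 | step 8 | 5-acetyl-4-hydroxy-2-iodophenyl acetate | CC(=O)Oc1cc(C(C)=O)c(O)cc1I
F4 | step 8 | (2S,3R)-2-{4-[2-(acetyloxy)-4-acetyl-5-hydroxyphenyl]-2-methylidenebut-3-yn-1-yl}-3-{4-[(tert-butyldimethylsilyl)oxy]-3-methoxyphenyl}-3-hydroxypropyl acetate | COc1cc([C@H](O)[C@@H](CC(=C)C#Cc2cc(O)c(C(C)=O)cc2OC(C)=O)COC(C)=O)ccc1O[Si](C)(C)C(C)(C)C
F5 | step 9 | (2S,3R)-2-{2-[6-acetyl-5-(prop-2-en-1-yloxy)-1-benzofuran-2-yl]prop-2-en-1-yl}-3-{4-[(tert-butyldimethylsilyl)oxy]-3-methoxyphenyl}-3-hydroxypropyl acetate | COc1cc([C@H](O)[C@@H](CC(=C)c2cc3cc(OCC=C)c(C(C)=O)cc3o2)COC(C)=O)ccc1O[Si](C)(C)C(C)(C)C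
F6 | step 9 | [(2R,3S)-5-[6-acetyl-5-(prop-2-en-1-yloxy)-1-benzofuran-2-yl]-2-{4-[(tert-butyldimethylsilyl)oxy]-3-methoxyphenyl}-3,4-dihydro-2H-pyran-3-yl]methyl acetate | COc1cc([C@@H]2OC=C(c3cc4cc(OCC=C)c(C(C)=O)cc4o3)C[C@H]2COC(C)=O)ccc1O[Si](C)(C)C(C)(C)C
F7 | step 9 | [(2R,3S)-5-(6-acetyl-5-hydroxy-1-benzofuran-2-yl)-2-{4-[(tert-butyldimethylsilyl)oxy]-3-methoxyphenyl}-3,4-dihydro-2H-pyran-3-yl]methyl acetate | COc1cc([C@@H]2OC=C(c3cc4cc(O)c(C(C)=O)cc4o3)C[C@H]2COC(C)=O)ccc1O[Si](C)(C)C(C)(C)C
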